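**Two flasks.** If I set this flask beside a thinner one, with the same Z but G at 0.056 M, the two look nearly alike at the start.

G 0.14 M; Z 14 mM; time 80 s

    G + Z ⇌ J + Z, rate k1*[G]*[Z] forward; the back reaction follows from the equilibrium constant (K1 = 1.81, k1 = 2.48 L mol⁻¹ s⁻¹)
    G ⇌ L (K2 = 0.359, k2 = 0.0407 s⁻¹)
    Z → Q (k3 = 0.0101 s⁻¹)
    G + Z → G.Z (k4 = 0.137 L mol⁻¹ s⁻¹)
    2 G → G2 (k5 = 0.0343 L mol⁻¹ s⁻¹)

- a species is counted by the G in it: one G2 counts as two
- a doubled species enters its step squared and goes two at a time
- the reaction counts as stopped when no species that holds the G changes by six tenths of a point or more over the second half of the time
- run time (flask): 80 s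

- which holds at 80 s: what has brought the reaction to rest, or that it has not come to rest (no working catalyst is left / all of G has reacted / it is still moving / forward and back rates have come level)
- conversion of G at 80 s
- amount of J at 80 s, in percent of the G charged

**The start.** Each G passes into J at a rate proportional to the rate constant of that step times [Z], and into L at the constant of that step. The forward ratio of the two is 0.853 in both flasks, since G cancels.

**Catalyst life.** This ratio falls as Z is lost, to Q and to G.Z. The second loss depends on G, so I treat the loss as pseudo-first-order, with [G] held at half its charge. The catalyst life τ, one over the sum of the two loss rates taken so, is the time in which Z falls by a factor e. Here τ is 50.8 s, and in the thinner flask 71.8 s. Because G itself takes Z away, the thinner flask keeps its catalyst longer, so I expect it to end with more J in percent of its charge. In this flask, 20.7 % of Z should remain at 80 s, so I do not expect a dead catalyst at that time. Live Z can still carry a step to the level of its forward and back rates, so this does not tell me whether the flask is still moving, and I leave that open. My reckoning gives no figure for conversion or J.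

**The forecast.** It says it is still moving, with conversion 70 % and J 41 %, holding that “the catalyst still has about a quarter of its activity”. I reckon slightly less Z than that.

**The run.** This flask gives it is still moving, with conversion 70.8 % and J 41.9 %, so the forecast holds. The forward ratio of J to L has dropped from 0.853 to 0.20, close to the 0.177 that τ gives. J shifts by 5 points at 10.4 mM or 21.8 mM of Z, and such a charge could put the forecast wrong. In the thinner flask, τ leaves 32.8 % of Z. The run gives 34.3 % of Z and J at 46.7 %.

(The constants used here come from no measurement; the flask was simulated.)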